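**Plan**
1. Retrosynthesis: remove the acetyl group, then cut the C-3–C-4 bond of the heptenoate chain (vinyl CH to carbinol carbon) to give (E)-iodoenoate 7 and hydroxy-aldehyde 17. 17 is cut at the ring C–CH3 bond and at the two ring bonds of a Michael/aldol annulation. 7 is cut at the vinyl CH (from iodoform) and at the malonate alkylation bond.
2. Forward: malonate alkylation, diiodomethylation and decarboxylative elimination give 7. The 3-methylglutarate half-ester gives aldehyde 11, the cyclohexenone ring is built by organocatalytic Michael addition to butenone and aldol condensation, and MeLi addition, desilylation and oxidation give 17. A Ni/Cr coupling joins 7 and 17, and acetylation comes last.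
3. Stereochemistry: chain C-6 comes from the (R)-half-ester; the ring attachment carbon from the (S)-prolinol ether catalyst; the ring carbinol carbon from axial MeLi attack (epimers separable); chain C-4 from the chiral Cr ligand; the E-alkene from the decarboxylative elimination, retained in the coupling.
4. Enabling feature: the chain carbinol C-4 is allylic to the C-2=C-3 enoate and trans to the ester, so a C-3 alkenylchromium can add to the aldehyde without lactonisation. C-4 is flanked by the C-5 methylene, so there is no epimerisable α-centre. The only other hydroxyl is the tertiary carbinol of the cyclohexene ring, which Cr(III) chemistry tolerates unprotected.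

Key step: step 12

Assumption: methyl hydrogen (R)-3-methylglutarate and 5-bromo-2-methylpent-2-ene are taken as catalogue compounds; the oxazoline–sulfonamide ligand of step 12 is accessible in both antipodes, and the one that directs Re-face addition is used.

**Step 1**
Reactants: 1 diethyl malonate; 2 5-bromo-2-methylpent-2-ene
Product: 3 diethyl 2-(4-methylpent-3-en-1-yl)propanedioate
Conditions: NaH, excess 1, THF/DMF, 0 to 60 °C
Reagents that add atoms: none
Why: Malonic ester alkylation of a soft stabilised enolate with an unhindered primary bromide, with excess malonate to suppress dialkylation.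

**Step 2**
Reactants: 3 diethyl 2-(4-methylpent-3-en-1-yl)propanedioate
Product: 4 diethyl 2-(diiodomethyl)-2-(4-methylpent-3-en-1-yl)propanedioate
Conditions: NaH, CHI3, Et2O, reflux
Reagents that add atoms: iodoform, IC(I)I
Why: C-diiodomethylation of a monoalkylmalonate enolate with iodoform, a known route to the precursors of (E)-3-iodo-2-alkylacrylic acids; the enolate should outcompete the isolated trisubstituted alkene.

**Step 3**
Reactants: 4 diethyl 2-(diiodomethyl)-2-(4-methylpent-3-en-1-yl)propanedioate
Product: 6 (2E)-2-(iodomethylidene)-6-methylhept-5-enoic acid, via dipotassium malonate 5 (not isolated)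
Conditions: KOH, EtOH/H2O, reflux; then aq. HCl
Reagents that add atoms: potassium hydroxide, [K+].[OH-]
Why: Saponification followed by decarboxylative elimination of iodide (a Grob-type fragmentation), which for this substrate class gives the E-iodoacrylic acid with iodine trans to the carboxyl group.

**Step 4**
Reactants: 6 (2E)-2-(iodomethylidene)-6-methylhept-5-enoic acid
Product: 7 methyl (2E)-2-(iodomethylidene)-6-methylhept-5-enoate
Conditions: MeI, K2CO3, DMF, rt
Reagents that add atoms: iodomethane, CI
Why: O-alkylation of the carboxylate (SN2 esterification) under conditions that leave the alkenyl iodide and its geometry untouched.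

**Step 5**
Reactants: 8 (3R)-5-methoxy-3-methyl-5-oxopentanoic acid (methyl hydrogen (R)-3-methylglutarate)
Product: 9 methyl (3R)-5-hydroxy-3-methylpentanoate
Conditions: BH3·SMe2, THF, 0 °C to rt; MeOH, aq. work-up
Reagents that add atoms: none
Why: Chemoselective borane reduction of a carboxylic acid in the presence of a methyl ester, which differentiates the two arms of the glutarate and carries the stereocentre through unchanged.

**Step 6**
Reactants: 9 methyl (3R)-5-hydroxy-3-methylpentanoate
Product: 10 methyl (3R)-5-[(tert-butyldimethylsilyl)oxy]-3-methylpentanoate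
Conditions: TBSCl, imidazole, DMF, rt
Reagents that add atoms: tert-butyldimethylsilyl chloride, CC(C)(C)[Si](C)(C)Cl
Why: Standard silylation of a primary alcohol, which also prevents lactonisation of the δ-hydroxy ester.

**Step 7**
Reactants: 10 methyl (3R)-5-[(tert-butyldimethylsilyl)oxy]-3-methylpentanoate
Product: 11 (3R)-5-[(tert-butyldimethylsilyl)oxy]-3-methylpentanal
Conditions: DIBAL-H (1.1 equiv), CH2Cl2, −78 °C; Rochelle salt
Reagents that add atoms: none
Why: Partial DIBAL-H reduction of a methyl ester to the aldehyde through the tetrahedral aluminate, which is stable at low temperature.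

**Step 8**
Reactants: 11 (3R)-5-[(tert-butyldimethylsilyl)oxy]-3-methylpentanal; 12 but-3-en-2-one
Product: 14 (4S)-4-[(2R)-4-[(tert-butyldimethylsilyl)oxy]butan-2-yl]cyclohex-2-en-1-one, via keto-aldehyde 13 (not isolated)
Conditions: (S)-α,α-diphenylprolinol methyl ether (5 mol %), ethyl 3,4-dihydroxybenzoate (20 mol %), neat, 4 °C; then LiOH (cat.), i-PrOH, rt
Reagents that add atoms: none
Why: Enamine-catalysed Michael addition followed by intramolecular aldol condensation (organocatalytic Robinson annulation), precedented for β-methyl-branched aldehydes; the (S)-catalyst shields one enamine face so the enone adds to the other, which should set the 2S centre of 13 and hence 4S in 14.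

**Step 9**
Reactants: 14 (4S)-4-[(2R)-4-[(tert-butyldimethylsilyl)oxy]butan-2-yl]cyclohex-2-en-1-one
Product: 15 (1R,4S)-4-[(2R)-4-[(tert-butyldimethylsilyl)oxy]butan-2-yl]-1-methylcyclohex-2-en-1-ol
Conditions: MeLi, Et2O, −78 °C; H2O; chromatography
Reagents that add atoms: methyllithium, [Li]C
Why: 1,2-Addition of an organolithium to the enone carbonyl; axial attack on the half-chair with the side chain pseudo-equatorial places CH3 cis and OH trans to the side chain (1R), and the C-1 epimer, a diastereomer, should be separable on silica.

**Step 10**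
Reactants: 15 (1R,4S)-4-[(2R)-4-[(tert-butyldimethylsilyl)oxy]butan-2-yl]-1-methylcyclohex-2-en-1-ol
Product: 16 (1R,4S)-4-[(2R)-4-hydroxybutan-2-yl]-1-methylcyclohex-2-en-1-ol
Conditions: TBAF, THF, rt
Reagents that add atoms: none
Why: Fluoride-mediated cleavage of the primary silyl ether under non-acidic conditions, which the acid-sensitive tertiary allylic alcohol should survive.

**Step 11**
Reactants: 16 (1R,4S)-4-[(2R)-4-hydroxybutan-2-yl]-1-methylcyclohex-2-en-1-ol
Product: 17 (3R)-3-[(1S,4R)-4-hydroxy-4-methylcyclohex-2-en-1-yl]butanal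
Conditions: Dess–Martin periodinane, pyridine, CH2Cl2, 0 °C
Reagents that add atoms: none
Why: Dess–Martin oxidation of the primary alcohol; the tertiary alcohol cannot be oxidised, the buffered non-chromium conditions avoid allylic transposition, and the trans ring geometry prevents lactol formation.

**Step 12**
Reactants: 17 (3R)-3-[(1S,4R)-4-hydroxy-4-methylcyclohex-2-en-1-yl]butanal; 7 methyl (2E)-2-(iodomethylidene)-6-methylhept-5-enoate
Product: 18 methyl (2E,4S,6R)-4-hydroxy-6-[(1S,4R)-4-hydroxy-4-methylcyclohex-2-en-1-yl]-2-(4-methylpent-3-en-1-yl)hept-2-enoate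
Conditions: CrCl2 (15 mol %), chiral oxazoline–sulfonamide ligand (17 mol %), proton sponge (17 mol %), NiCl2·(2,9-dimethyl-1,10-phenanthroline) (2 mol %), Mn (2 equiv), Cp2ZrCl2 (2.2 equiv), LiCl, MeCN, rt; aq. work-up
Reagents that add atoms: none
Why: Ni(0) inserts into the C–I bond of 7 with retention, the alkenyl group is passed to Cr(III) bearing the chiral sulfonamide ligand, and the alkenylchromium adds to the aldehyde of 17; Cp2ZrCl2 takes over the alkoxide and Mn returns Cr(III) to Cr(II). The closest known reaction type is the catalytic asymmetric Nozaki–Hiyama–Kishi alkenylation of aldehydes with β-iodo-enoates. No ring is closed. The new C-4 stereocentre (S) is set by the Cr ligand, which should deliver the alkenyl group to the Re face of the aldehyde; the β-methyl centre at C-6 exerts little 1,3-induction, so reagent control decides. The step needs chemoselectivity for the aldehyde over the ester and tolerance of the free tertiary allylic alcohol, both secured by the non-basic, aldehyde-selective alkenylchromium(III). It also needs retention of the E geometry, secured because the ester trans to chromium is the stable arrangement and the product cannot lactonise.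

**Step 13**
Reactants: 18 methyl (2E,4S,6R)-4-hydroxy-6-[(1S,4R)-4-hydroxy-4-methylcyclohex-2-en-1-yl]-2-(4-methylpent-3-en-1-yl)hept-2-enoate
Product: 19 methyl (2E,4S,6R)-4-(acetyloxy)-6-[(1S,4R)-4-hydroxy-4-methylcyclohex-2-en-1-yl]-2-(4-methylpent-3-en-1-yl)hept-2-enoate
Conditions: Ac2O, pyridine, CH2Cl2, 0 °C to rt
Reagents that add atoms: acetic anhydride, CC(=O)OC(C)=O
Why: Site-selective acylation of the secondary allylic alcohol; the tertiary ring alcohol is too hindered to react without a stronger acyl-transfer catalyst or heat.

**Compound list**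
1 | diethyl malonate | CCOC(=O)CC(=O)OCC | starting material
2 | 5-bromo-2-methylpent-2-ene | CC(C)=CCCBr | starting material
3 | diethyl 2-(4-methylpent-3-en-1-yl)propanedioate | CCOC(=O)C(CCC=C(C)C)C(=O)OCC | intermediate
4 | diethyl 2-(diiodomethyl)-2-(4-methylpent-3-en-1-yl)propanedioate | CCOC(=O)C(CCC=C(C)C)(C(I)I)C(=O)OCC | intermediate
5 | dipotassium 2-(diiodomethyl)-2-(4-methylpent-3-en-1-yl)propanedioate (not isolated) | [K+].[K+].[O-]C(=O)C(CCC=C(C)C)(C(I)I)C([O-])=O | intermediate
6 | (2E)-2-(iodomethylidene)-6-methylhept-5-enoic acid | OC(=O)/C(=C/I)CCC=C(C)C | intermediate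
7 | methyl (2E)-2-(iodomethylidene)-6-methylhept-5-enoate | COC(=O)/C(=C/I)CCC=C(C)C | intermediate
8 | (3R)-5-methoxy-3-methyl-5-oxopentanoic acid | COC(=O)C[C@H](C)CC(=O)O | starting material
9 | methyl (3R)-5-hydroxy-3-methylpentanoate | COC(=O)C[C@H](C)CCO | intermediate
10 | methyl (3R)-5-[(tert-butyldimethylsilyl)oxy]-3-methylpentanoate | COC(=O)C[C@H](C)CCO[Si](C)(C)C(C)(C)C | intermediate
11 | (3R)-5-[(tert-butyldimethylsilyl)oxy]-3-methylpentanal | O=CC[C@H](C)CCO[Si](C)(C)C(C)(C)C | intermediate
12 | but-3-en-2-one | CC(=O)C=C | starting material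
13 | (2S)-2-[(2R)-4-[(tert-butyldimethylsilyl)oxy]butan-2-yl]-5-oxohexanal (not isolated) | CC(C)(C)[Si](C)(C)OCC[C@@H](C)[C@H](CCC(C)=O)C=O | intermediate
14 | (4S)-4-[(2R)-4-[(tert-butyldimethylsilyl)oxy]butan-2-yl]cyclohex-2-en-1-one | CC(C)(C)[Si](C)(C)OCC[C@@H](C)[C@H]1C=CC(=O)CC1 | intermediate
15 | (1R,4S)-4-[(2R)-4-[(tert-butyldimethylsilyl)oxy]butan-2-yl]-1-methylcyclohex-2-en-1-ol | CC(C)(C)[Si](C)(C)OCC[C@@H](C)[C@H]1C=C[C@](C)(O)CC1 | intermediate
16 | (1R,4S)-4-[(2R)-4-hydroxybutan-2-yl]-1-methylcyclohex-2-en-1-ol | OCC[C@@H](C)[C@H]1C=C[C@](C)(O)CC1 | intermediate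
17 | (3R)-3-[(1S,4R)-4-hydroxy-4-methylcyclohex-2-en-1-yl]butanal | O=CC[C@@H](C)[C@H]1C=C[C@](C)(O)CC1 | intermediate
18 | methyl (2E,4S,6R)-4-hydroxy-6-[(1S,4R)-4-hydroxy-4-methylcyclohex-2-en-1-yl]-2-(4-methylpent-3-en-1-yl)hept-2-enoate | COC(=O)/C(=C/[C@H](C[C@@H](C)[C@H]1C=C[C@](C)(O)CC1)O)CCC=C(C)C | intermediate
19 | methyl (2E,4S,6R)-4-(acetyloxy)-6-[(1S,4R)-4-hydroxy-4-methylcyclohex-2-en-1-yl]-2-(4-methylpent-3-en-1-yl)hept-2-enoate | COC(=O)/C(=C/[C@H](C[C@@H](C)[C@H]1C=C[C@](C)(O)CC1)OC(C)=O)CCC=C(C)C | target

**Count and risks**
Total steps: 13 (4 to iodoenoate 7, 7 to aldehyde 17, 2 after the union). Longest linear sequence: 9 steps (8 to 19, steps 5–13).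

Steps most likely to fail:

1. Step 12. Facial selection at the aldehyde rests on the chromium ligand alone and may be incomplete, and reductive dimerisation of the iodoenoate can compete. The fallback sets out from 18 as delivered by the coupling, whatever its purity at C-4. Dess–Martin oxidation of the secondary allylic alcohol (the tertiary alcohol is inert) would give methyl (2E,6R)-6-[(1S,4R)-4-hydroxy-4-methylcyclohex-2-en-1-yl]-2-(4-methylpent-3-en-1-yl)-4-oxohept-2-enoate F1. Corey–Bakshi–Shibata reduction with the (R)-oxazaborolidine and catecholborane at −78 °C, the alkenyl group acting as the large substituent, should then return to 18 with the 4S configuration set by the reagent.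

2. Step 9. Methyl addition to the enone carbonyl may show poor facial selectivity, and γ-deprotonation could erode the adjacent ring stereocentre. The fallback sets out from 14. A Corey–Chaykovsky reaction with dimethylsulfonium methylide (irreversible 1,2-addition along the axial trajectory) would give the spiro-epoxide (3R,6S)-6-[(2R)-4-[(tert-butyldimethylsilyl)oxy]butan-2-yl]-1-oxaspiro[2.5]oct-4-ene F2, with the oxirane oxygen trans to the side chain. Hydride opening at the oxirane CH2 with LiEt3BH should convert it into the methyl carbinol and come back to the route at 15.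

3. Step 8. Catalyst control in the Michael addition may be insufficient if the catalyst and the β-methyl stereocentre are mismatched, giving a mixture at the new α-centre. The fallback sets out from 11 and replaces catalyst control by auxiliary control. Condensation with RAMP would give the RAMP hydrazone of 11 F3. Deprotonation with LDA and alkylation with 2-(2-iodoethyl)-2-methyl-1,3-dioxolane would give the α-alkylated RAMP hydrazone F4; RAMP is chosen because the original substituent outranks the new chain, so it should give the 2S centre. Two-phase oxalic acid cleavage would release (2S)-2-[(2R)-4-[(tert-butyldimethylsilyl)oxy]butan-2-yl]-4-(2-methyl-1,3-dioxolan-2-yl)butanal F5. Ketal hydrolysis (PPTS, wet acetone) comes back to the route at 13, which is closed to 14 with LiOH in i-PrOH as in step 8.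

**Further compounds**
F1 | step 12 | methyl (2E,6R)-6-[(1S,4R)-4-hydroxy-4-methylcyclohex-2-en-1-yl]-2-(4-methylpent-3-en-1-yl)-4-oxohept-2-enoate | COC(=O)/C(=C/C(=O)C[C@@H](C)[C@H]1C=C[C@](C)(O)CC1)CCC=C(C)C
F2 | step 9 | (3R,6S)-6-[(2R)-4-[(tert-butyldimethylsilyl)oxy]butan-2-yl]-1-oxaspiro[2.5]oct-4-ene | CC(C)(C)[Si](C)(C)OCC[C@@H](C)[C@H]1C=C[C@]2(OC2)CC1
F3 | step 8 | RAMP hydrazone of 11 | CC(C)(C)[Si](C)(C)OCC[C@@H](C)C/C=N/N1CCC[C@@H]1COC
F4 | step 8 | α-alkylated RAMP hydrazone (hydrazone of aldehyde F5) | CC(C)(C)[Si](C)(C)OCC[C@@H](C)[C@H](CCC1(C)OCCO1)/C=N/N1CCC[C@@H]1COC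
F5 | step 8 | (2S)-2-[(2R)-4-[(tert-butyldimethylsilyl)oxy]butan-2-yl]-4-(2-methyl-1,3-dioxolan-2-yl)butanal | CC(C)(C)[Si](C)(C)OCC[C@@H](C)[C@H](CCC1(C)OCCO1)C=O
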